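At 20.0 h the oak run, charged with twice the substrate of the ash run, stands about half as far from the symmetric case of equal isomer of the product and target.

| setting | ash | maple | oak | flask |
|---|---|---|---|---|
| substrate | 18 mM | 18 mM | 36 mM | 18 mM |
| coupling partner | 2 equiv | 2 equiv | 2 equiv | 2.00 equiv |
| protic impurity | 1.8 mM | 1.8 mM | 1.8 mM | 1.80 mM |
| catalyst | 0.14 mol% | 0.22 mol% | 0.1 mol% | 0.1 mol% |
| remark | run made earlier | run made earlier | run made earlier |  |
| time |  |  |  | 15 h |

| run | time / h | isomer of the product / % | target / % | substrate / % |
|---|---|---|---|---|
| ash | 5.00 | 14.5 | 11.7 | 67.4 |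
| ash | 10.0 | 11.3 | 5.7 | 78.8 |
| ash | 15.0 | 8.6 | 0.8 | 83.7 |
| ash | 20.0 | 6.2 | 1.9 | 88.1 |
| maple | 2.50 | 16.8 | 13.5 | 54.8 |
| maple | 6.00 | 12.9 | 6.3 | 69.3 |
| maple | 12.0 | 10.9 | 4.7 | 80.8 |
| maple | 20.0 | 6.5 | 2.3 | 87.3 |
| oak | 2.50 | 20.1 | 20.6 | 38.4 |
| oak | 6.00 | 17.2 | 15.8 | 53.5 |
| oak | 12.0 | 13.2 | 11.7 | 65.3 |
| oak | 20.0 | 9.4 | 5.4 | 76.1 |

(readings scatter by 1 percentage point)

- ratio of isomer of the product to target at 30 s
- ratio of isomer of the product to target at 20 min
- ratio of isomer of the product to target at 15 h
- which of isomer of the product and target there is more of at 15 h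

- a reading or a percentage of target counts all its forms, free or not
- a reading of substrate is of its free form alone

That distance is the lean, ln([isomer of the product]/[target]), zero at equal amounts. Its worth depends on how well each number is known. From the ash run to the maple run the catalyst loading rises by a factor 1.57, yet the lean at 20.0 h goes only from 1.18 to 1.04, a gap smaller than the 0.526 that one standard deviation on the late ash target reading makes. The same deviation on the ash isomer reading makes 0.161, so the late target readings and the substrate charge are what must be known well. Substrate charge times lean at 20.0 h gives: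

ash 21.3 mM, maple 18.7 mM, oak 20.0 mM

The ash target reading at 15.0 h, 0.8%, is smaller than the scatter, so the reckoning here takes the mean of the ash leans at 10.0 h and 20.0 h:

W = 16.8 mM

This lean charge, substrate charge times lean at 15 h, gives for the flask:

ratio = exp(W/[substrate]) = 2.54

The readings begin at 2.50 h, later than both early times, so this reckoning offers no early ratio. The forecast gives 0.93, 0.95 and 2.5, with isomer of the product ahead, holding that “the course does not depend on catalyst loading”.

The flask gives 0.475, 0.509 and 2.78, with isomer of the product ahead, 8.65% against 3.11%.

    substrate + coupling partner ⇌ isomer of the product (K = 620 /M, k = 0.570 /M/min)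
    target + catalyst ⇌ isomer of the product + catalyst, rate k2*[catalyst]*[target] forward; the back reaction follows from the equilibrium constant (k = 600 /M/min)
    coupling partner → decomposed reagent (k = 0.0630 /min)
    substrate + coupling partner ⇌ target (K = 12.0 /M, k = 1.20 /M/min)
    substrate + target ⇌ idle adduct, settled at all times (K = 2300 /M)
    coupling partner + protic impurity → quenched reagent (k = 14.0 /M/min)

The forecast's first ratio is about twice the flask's, whose target leads until the two level at 2.85 h. The flask's lean charge comes to 18.4 mM against the carried 16.8 mM. The same flask with 11 mM of substrate reckons as exp(W/[substrate]) = 4.61, and that neighbouring flask gives 6.42 at 15 h, higher than reckoned.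

The readings were generated by integration with made-up constants, and the scatter is random.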